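The numbers in the tables are calculated from invented constants.

The autumn flask has grown slow: it gained 6.5 percentage points between 2.00 h and 5.00 h, but 2.2 points over the 10.0 h up to 25.0 h, where it reads 22.0 %. At that last pace I get 23.1 % by 30 h, and the pace is still falling, so I expect little from waiting. Yet the charge has room for 70.0 %, if one reagent goes into each product.

| setting | autumn | dawn | flask |
|---|---|---|---|
| starting material | 39 mM | 39 mM | 39 mM |
| reagent | 27.3 mM | 55 mM | 27.3 mM |
| free catalyst | 0.35 mM | 0.35 mM | 0.35 mM |
| temperature | 80 °C | 80 °C | 80 °C |
| remark | the very flask that is asked about, followed so far | run made earlier |  |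
| time |  |  | 30 h |

- autumn (time / h: product / %): 2.00: 3.4; 3.00: 5.0; 5.00: 9.9; 8.00: 13.9; 15.0: 19.8; 25.0: 22.0
- dawn (time / min: product / %): 5.00: 0; 15.0: 0.4; 25.0: 0.4; 40.0: 0.4; 60.0: 1.3; 80.0: 2.3

(each reading ± 0.3 percentage points)

1. product, in percent of the starting material first charged, at 30 h
2. which option adds most product ("none" when 2 percentage points or less is all one gets) (Wednesday's / Saturday's / Thursday's / Sunday's / none)
3. product present, in percent of the starting material first charged, after Wednesday's
4. product present, in percent of the starting material first charged, after Thursday's

- Wednesday's: change nothing and wait 15 h more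
- Saturday's: at 30 h add reagent, 100 % of the amount charged, then wait 15 h
- Thursday's: at 30 h raise the temperature by 15 K, then wait 15 h
- Sunday's: at 30 h add free catalyst, 100 % of the amount charged, then wait 15 h

- additions leave the volume as it is
- the earlier runs do not show what temperature does; that part of a forecast is a guess
- a reading or a percentage of product counts all its forms, free or not

I carry one number. The autumn flask has made 8.58 mM of product from 27.3 mM of reagent, so its reagent yield is 31.4 %, the product made per reagent charged. I cannot read reagent, but the dawn flask, which started with [reagent] at 55 mM, gained 1 point in the 20.0 min up to 80.0 min, a faster pace than the autumn flask's early one. So my bet is that the autumn flask is waiting for reagent. A second charge at the same yield adds 22 points, and I choose Saturday's. I leave the temperature alone, as the earlier runs do not show what it does.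

The forecast gives 22.7 % at 30 h (22 % to 23.6 %), 23.4 % after Wednesday's and 23.8 % after Thursday's, and it picks Sunday's: “Fresh catalyst should add roughly 10 points”. We part on that choice.

The flask gives 22.1 % at 30 h, 22.3 % after Wednesday's and 22.3 % after Thursday's, and the best option is Saturday's.

    reagent + catalyst intermediate → free catalyst + product (k = 0.250 /M/s, Ea = 60.0 kJ/mol)
    2 reagent → homo dimer (k = 0.00210 /M/s, Ea = 70.0 kJ/mol)
    starting material + free catalyst ⇌ free catalyst + open intermediate (K = 0.380, k = 0.0550 /M/s, Ea = 75.0 kJ/mol, ΔH = 22.0 kJ/mol)
    free catalyst + open intermediate ⇌ catalyst intermediate (K = 170 /M, k = 0.690 /M/s, Ea = 53.0 kJ/mol, ΔH = −5.00 kJ/mol)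
    crystals ⇌ product, rate k5*(cs5 - [product]) while solid is left; crystals form when [product] > cs5 (solubility = 14.0 mM, k = 0.00900 /s)
    (constants at 80 °C)

Saturday's adds 25 points against my 22 points, while Sunday's adds 0.22 points. At 30.0 h the autumn flask holds 0.314 % of its reagent, the limiting reagent here. The same run without the shrinking supply gives 72.2 % instead of 22.1 %, and without the loss to homo dimer it gives 59.9 %. For the neighbour flask, with 98 mM of starting material and the same reagent, my yield gives 8.75 %; it stands at 11.2 %, a reagent yield of 40.2 %.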